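**Retrosynthetic overview**
1. The last step is one neutral hydrogenation of a tri-O-benzyl (E)-alkene. It saturates C2'=C3' of the tether and removes all three benzyl ethers.
2. Key disconnection: olefin cross metathesis at C2'=C3'. It joins an allyl-dihydroisocoumarin half (16 skeletal atoms) to a butenyl mevalonate half (14 skeletal atoms).
3. The lactone half comes from lactonisation of a hydroxy amide. That amide arises from hydroquinone (two directed ortho metalations) and (R)-2-allyloxirane, itself made from (R)-epichlorohydrin.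
4. The ester half comes from (S)-but-3-en-2-ol and (R)-5-benzyloxy-3-hydroxy-3-methylpentanoic acid. The acid is made from but-3-yn-1-ol by carboalumination, Sharpless epoxidation, hydride opening and oxidation.
5. Ring order: benzene ring A is bought. Lactone ring B is the only ring built, and it is closed inside the lactone half before the coupling.

Assumption: the SMILES is read as 3R (lactone carbon), 4'S (side-chain carbinol) and 3''R (mevalonate carbon), and (R)-epichlorohydrin and (S)-but-3-en-2-ol are bought enantiopure.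

**Fragment 1 (lactone half)**

Step 1
Reactants: 1 hydroquinone (benzene-1,4-diol)
Product: 2 1,4-bis(methoxymethoxy)benzene
Conditions: NaH (2.4 equiv), MOMCl (2.4 equiv), DMF, 0 °C to rt
Reagents that add atoms: chloromethyl methyl ether (MOMCl), COCCl
Why: Williamson O-alkylation of the bis-phenoxide gives two MOM acetals, which protect the hydroquinone and act as ortho-directing groups for the lithiations that follow.

Step 2
Reactants: 2 1,4-bis(methoxymethoxy)benzene
Product: 4 N,N-diethyl-2,5-bis(methoxymethoxy)benzamide, via aryllithium 3 (not isolated)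
Conditions: n-BuLi (1.05 equiv), TMEDA, THF, 0 °C, 1 h; then Et2NCOCl, −78 °C to rt
Reagents that add atoms: N,N-diethylcarbamoyl chloride, CCN(CC)C(=O)Cl
Why: Directed ortho metalation at one of four equivalent C–H positions gives a single aryllithium, and its acyl substitution on the carbamoyl chloride stops at the tertiary amide, which resists a second addition.

Step 3
Reactants: 5 (R)-epichlorohydrin
Product: 6 (2R)-1-chloropent-4-en-2-ol
Conditions: CH2=CHMgBr (1.2 equiv), CuI (10 mol %), THF, −40 to −20 °C; then H2O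
Reagents that add atoms: vinylmagnesium bromide, C=C[Mg]Br
Why: Copper-catalysed SN2 opening takes place at the unsubstituted epoxide carbon, so the C–O bond at the stereocentre is never broken and the R configuration is carried over.

Step 4
Reactants: 6 (2R)-1-chloropent-4-en-2-ol
Product: 7 (2R)-2-(prop-2-en-1-yl)oxirane ((R)-2-allyloxirane)
Conditions: powdered NaOH (2 equiv), Et2O, rt; distil
Reagents that add atoms: none
Why: Intramolecular Williamson closure has the alkoxide displace the primary chloride, so the stereocentre keeps its C–O bond and stays R.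

Step 5
Reactants: 4 N,N-diethyl-2,5-bis(methoxymethoxy)benzamide; 7 (R)-2-allyloxirane
Product: 10 N,N-diethyl-2-[(2R)-2-hydroxypent-4-en-1-yl]-3,6-bis(methoxymethoxy)benzamide, via aryllithium 8 (not isolated), via arylmagnesium bromide 9 (not isolated)
Conditions: s-BuLi (1.1 equiv), TMEDA, THF, −78 °C, 1 h; MgBr2 (1.15 equiv, Et2O solution), −78 to 0 °C; CuI (15 mol %), 7 (1.3 equiv), −20 °C to rt; then H2O
Reagents that add atoms: none
Why: Directed ortho metalation goes to C6, where the amide and the neighbouring OMOM group cooperate, and after Li-to-Mg exchange the copper-catalysed SN2 opening at the epoxide CH2 carries the R carbinol of 7 unchanged into the future C3.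

Step 6
Reactants: 10 N,N-diethyl-2-[(2R)-2-hydroxypent-4-en-1-yl]-3,6-bis(methoxymethoxy)benzamide
Product: 12 (3R)-5,8-dihydroxy-3-(prop-2-en-1-yl)-3,4-dihydro-1H-isochromen-1-one, via triol amide 11 (not isolated)
Conditions: 3 M HCl in MeOH, 45 °C, 2 h, evaporate; then p-TsOH·H2O (1.3 equiv), toluene, 100 °C, argon
Reagents that add atoms: none
Why: Acetal exchange with methanol removes both MOM groups as volatile dimethoxymethane (evaporated, so no Prins or hydroxymethylation chemistry follows), and the acid-promoted N-to-O acyl transfer then closes ring B at the carbonyl carbon, leaving the C3–O bond and its R configuration intact.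

Step 7
Reactants: 12 (3R)-5,8-dihydroxy-3-(prop-2-en-1-yl)-3,4-dihydro-1H-isochromen-1-one
Product: 13 (3R)-5,8-bis(benzyloxy)-3-(prop-2-en-1-yl)-3,4-dihydro-1H-isochromen-1-one
Conditions: BnBr (2.6 equiv), K2CO3 (3 equiv), DMF, 55 °C, argon
Reagents that add atoms: benzyl bromide, BrCc1ccccc1
Why: Williamson benzylation of both phenols (warming overcomes the hydrogen bond of the 8-OH) masks the air-sensitive hydroquinone with groups that leave under the neutral final hydrogenation.

**Fragment 2 (ester half)**

Step 8
Reactants: 14 but-3-yn-1-ol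
Product: 15 4-(benzyloxy)but-1-yne
Conditions: NaH (1.1 equiv), BnBr (1.05 equiv), Bu4NI (5 mol %), THF, 0 °C to rt
Reagents that add atoms: benzyl bromide, BrCc1ccccc1
Why: Williamson etherification of the alkoxide works because NaH does not deprotonate the terminal alkyne under these conditions.

Step 9
Reactants: 15 4-(benzyloxy)but-1-yne
Product: 18 (2E)-5-(benzyloxy)-3-methylpent-2-en-1-ol, via alkenylalane 16 (not isolated), via lithium alanate 17 (not isolated)
Conditions: Me3Al (2 equiv), Cp2ZrCl2 (0.25 equiv), CH2Cl2, 0 °C to rt, 12 h; evaporate, hexane; n-BuLi (1.0 equiv), THF, 0 °C; (CH2O)n (3 equiv), rt; then H2O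
Reagents that add atoms: trimethylaluminium, C[Al](C)C; formaldehyde (as paraformaldehyde), C=O
Why: Negishi zirconium-catalysed carboalumination adds Me and Al syn with Al at the terminus, and the derived ate complex transfers its alkenyl group to formaldehyde with retention, giving only the E allylic alcohol.

Step 10
Reactants: 18 (2E)-5-(benzyloxy)-3-methylpent-2-en-1-ol
Product: 19 {(2R,3R)-3-[2-(benzyloxy)ethyl]-3-methyloxiran-2-yl}methanol
Conditions: Ti(OiPr)4 (10 mol %), D-(−)-diethyl tartrate (12 mol %), t-BuOOH (2 equiv, decane), 4 Å MS, CH2Cl2, −20 °C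
Reagents that add atoms: tert-butyl hydroperoxide, CC(C)(C)OO
Why: In this Katsuki–Sharpless asymmetric epoxidation the substrate has the geraniol substitution pattern, for which L-(+)-tartrate gives the (2S,3S)-epoxide, so D-(−)-tartrate gives the (2R,3R)-epoxide and sets the quaternary C–O stereocentre (about 95% ee expected).

Step 11
Reactants: 19 {(2R,3R)-3-[2-(benzyloxy)ethyl]-3-methyloxiran-2-yl}methanol
Product: 20 (3S)-5-(benzyloxy)-3-methylpentane-1,3-diol
Conditions: NaAlH2(OCH2CH2OMe)2 (1.5 equiv), THF, 0 °C to rt; then H2O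
Reagents that add atoms: none
Why: Hydroxyl-directed hydride delivery from the bound alkoxyaluminate opens the epoxide by SN2 at the less hindered C2, so the C3–O bond is untouched and the descriptor changes to S only through CIP priorities.

Step 12
Reactants: 20 (3S)-5-(benzyloxy)-3-methylpentane-1,3-diol
Product: 21 (3R)-5-(benzyloxy)-3-hydroxy-3-methylpentanoic acid
Conditions: TEMPO (0.2 equiv), PhI(OAc)2 (2.4 equiv), MeCN/H2O 1:1, rt
Reagents that add atoms: water, O
Why: Oxoammonium (TEMPO) oxidation takes the primary alcohol through the aldehyde hydrate to the acid, while the tertiary alcohol cannot be oxidised and the benzyl ether is inert (the descriptor returns to R by priority only).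

Step 13
Reactants: 21 (3R)-5-(benzyloxy)-3-hydroxy-3-methylpentanoic acid; 22 (2S)-but-3-en-2-ol
Product: 23 (2S)-but-3-en-2-yl (3R)-5-(benzyloxy)-3-hydroxy-3-methylpentanoate
Conditions: 22 (1.8 equiv), DCC (1.3 equiv), DMAP (0.2 equiv), CH2Cl2, 0 °C to rt
Reagents that add atoms: none
Why: Steglich esterification acylates the oxygen of the secondary alcohol, so its C–O bond and S configuration are retained, and the hindered tertiary OH of 21 does not compete with the excess of 22.

**Coupling and end game**

Step 14
Reactants: 13 (3R)-5,8-bis(benzyloxy)-3-(prop-2-en-1-yl)-3,4-dihydro-1H-isochromen-1-one; 23 (2S)-but-3-en-2-yl (3R)-5-(benzyloxy)-3-hydroxy-3-methylpentanoate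
Product: 24 (2S,3E)-5-[(3R)-5,8-bis(benzyloxy)-1-oxo-3,4-dihydro-1H-isochromen-3-yl]pent-3-en-2-yl (3R)-5-(benzyloxy)-3-hydroxy-3-methylpentanoate
Conditions: 23 (2 equiv, excess recovered), second-generation Hoveyda–Grubbs catalyst RuCl2(H2IMes)(=CH-C6H4-2-OiPr) (5 mol %), 1,4-benzoquinone (10 mol %), CH2Cl2, 40 °C
Reagents that add atoms: none
Why: In this olefin cross metathesis the unhindered allyl group of 13 reacts fast and dimerises reversibly while the secondary allylic ester 23 dimerises slowly, so the cross product dominates (E favoured, geometry erased in step 15), ethene loss drives the reaction and no stereocentre is touched.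

Step 15
Reactants: 24 (2S,3E)-5-[(3R)-5,8-bis(benzyloxy)-1-oxo-3,4-dihydro-1H-isochromen-3-yl]pent-3-en-2-yl (3R)-5-(benzyloxy)-3-hydroxy-3-methylpentanoate
Product: 25 aspergimarin C, (2S)-5-[(3R)-5,8-dihydroxy-1-oxo-3,4-dihydro-1H-isochromen-3-yl]pentan-2-yl (3R)-3,5-dihydroxy-3-methylpentanoate
Conditions: H2 (1 atm), 10% Pd/C, EtOAc, rt; filter under argon
Reagents that add atoms: none
Why: Heterogeneous hydrogenation saturates the disubstituted alkene first and then hydrogenolyses the three benzyl ethers under neutral conditions, so the lactone, the secondary ester, the tertiary alcohol and all three stereocentres survive, and the freed primary OH meets no acid or base that could trigger mevalonolactone formation.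

**Compound list**
1 | hydroquinone | Oc1ccc(O)cc1 | starting material
2 | 1,4-bis(methoxymethoxy)benzene | COCOc1ccc(OCOC)cc1 | intermediate
3 | [2,5-bis(methoxymethoxy)phenyl]lithium | [Li]c1cc(OCOC)ccc1OCOC | intermediate
4 | N,N-diethyl-2,5-bis(methoxymethoxy)benzamide | CCN(CC)C(=O)c1cc(OCOC)ccc1OCOC | intermediate
5 | (R)-epichlorohydrin | ClC[C@H]1CO1 | starting material
6 | (2R)-1-chloropent-4-en-2-ol | ClC[C@H](O)CC=C | intermediate
7 | (2R)-2-(prop-2-en-1-yl)oxirane | C=CC[C@@H]1CO1 | intermediate
8 | [2-(diethylcarbamoyl)-3,6-bis(methoxymethoxy)phenyl]lithium | [Li]c1c(OCOC)ccc(OCOC)c1C(=O)N(CC)CC | intermediate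
9 | [2-(diethylcarbamoyl)-3,6-bis(methoxymethoxy)phenyl]magnesium bromide | Br[Mg]c1c(OCOC)ccc(OCOC)c1C(=O)N(CC)CC | intermediate
10 | N,N-diethyl-2-[(2R)-2-hydroxypent-4-en-1-yl]-3,6-bis(methoxymethoxy)benzamide | C=CC[C@@H](O)Cc1c(OCOC)ccc(OCOC)c1C(=O)N(CC)CC | intermediate
11 | N,N-diethyl-3,6-dihydroxy-2-[(2R)-2-hydroxypent-4-en-1-yl]benzamide | C=CC[C@@H](O)Cc1c(O)ccc(O)c1C(=O)N(CC)CC | intermediate
12 | (3R)-5,8-dihydroxy-3-(prop-2-en-1-yl)-3,4-dihydro-1H-isochromen-1-one | C=CC[C@@H]1Cc2c(O)ccc(O)c2C(=O)O1 | intermediate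
13 | (3R)-5,8-bis(benzyloxy)-3-(prop-2-en-1-yl)-3,4-dihydro-1H-isochromen-1-one | C=CC[C@@H]1Cc2c(OCc3ccccc3)ccc(OCc3ccccc3)c2C(=O)O1 | intermediate
14 | but-3-yn-1-ol | C#CCCO | starting material
15 | 4-(benzyloxy)but-1-yne | C#CCCOCc1ccccc1 | intermediate
16 | [(1E)-4-(benzyloxy)-2-methylbut-1-en-1-yl]dimethylalane | C[Al](C)/C=C(\C)CCOCc1ccccc1 | intermediate
17 | lithium [(1E)-4-(benzyloxy)-2-methylbut-1-en-1-yl](butyl)dimethylaluminate | [Li+].CCCC[Al-](C)(C)/C=C(\C)CCOCc1ccccc1 | intermediate
18 | (2E)-5-(benzyloxy)-3-methylpent-2-en-1-ol | OC/C=C(\C)CCOCc1ccccc1 | intermediate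
19 | {(2R,3R)-3-[2-(benzyloxy)ethyl]-3-methyloxiran-2-yl}methanol | OC[C@H]1O[C@]1(C)CCOCc1ccccc1 | intermediate
20 | (3S)-5-(benzyloxy)-3-methylpentane-1,3-diol | OCC[C@](C)(O)CCOCc1ccccc1 | intermediate
21 | (3R)-5-(benzyloxy)-3-hydroxy-3-methylpentanoic acid | OC(=O)C[C@](C)(O)CCOCc1ccccc1 | intermediate
22 | (2S)-but-3-en-2-ol | C[C@H](O)C=C | starting material
23 | (2S)-but-3-en-2-yl (3R)-5-(benzyloxy)-3-hydroxy-3-methylpentanoate | C[C@@H](C=C)OC(=O)C[C@](C)(O)CCOCc1ccccc1 | intermediate
24 | (2S,3E)-5-[(3R)-5,8-bis(benzyloxy)-1-oxo-3,4-dihydro-1H-isochromen-3-yl]pent-3-en-2-yl (3R)-5-(benzyloxy)-3-hydroxy-3-methylpentanoate | C[C@@H](/C=C/C[C@@H]1Cc2c(OCc3ccccc3)ccc(OCc3ccccc3)c2C(=O)O1)OC(=O)C[C@](C)(O)CCOCc1ccccc1 | intermediate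
25 | aspergimarin C | C[C@@H](CCC[C@@H]1Cc2c(O)ccc(O)c2C(=O)O1)OC(=O)C[C@](C)(O)CCO | target

**Counts**
Total step count: 15.
Longest linear sequence: 8 (steps 8, 9, 10, 11, 12, 13, 14, 15). The hydroquinone and epichlorohydrin lines each run 7 steps to the target.

**Three steps most likely to fail**

Step 5. The arylmetal is flanked by the amide and an OMOM group, so it may open the epoxide slowly, and bromide from MgBr2 can compete to give a bromohydrin.
The fallback drops the epoxide. It sets out from arylmagnesium bromide 9 and comes back at 10.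
Compound 9 is quenched with allyl bromide (CuI 5 mol %, −78 °C to rt), an electrophile that hindered benzamide anions accept readily. This gives N,N-diethyl-3,6-bis(methoxymethoxy)-2-(prop-2-en-1-yl)benzamide F1.
Lemieux–Johnson cleavage (OsO4 cat., NaIO4, 2,6-lutidine, dioxane/H2O) then gives N,N-diethyl-3,6-bis(methoxymethoxy)-2-(2-oxoethyl)benzamide F2.
Brown allylboration with (+)-B-allyldiisopinocampheylborane (from (−)-α-pinene; Et2O, −78 °C; NaOH/H2O2 work-up) sets the R carbinol by reagent control and delivers 10. Steps 3 and 4 are then not needed.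

Step 14. Two valuable olefins of comparable size are joined. The bulky secondary allylic ester may react slowly, 13 may end up as its homodimer, and an excess of 23 is costly.
The fallback moves the fragment union from the C=C bond to the ester bond. It sets out from 13 and 22 and comes back at 24.
Compound 13 is cross-metathesised with a five-fold excess of the cheap, small alcohol 22 (same ruthenium catalyst, CH2Cl2, 40 °C). This gives (3R)-5,8-bis(benzyloxy)-3-[(2E,4S)-4-hydroxypent-2-en-1-yl]-3,4-dihydro-1H-isochromen-1-one F3.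
F3 is then acylated with acid 21 (DCC, DMAP, CH2Cl2) to give 24.

Step 15. On palladium the allylic ester can suffer C–O hydrogenolysis, or the double bond can migrate towards the carbinol carbon, before saturation is complete.
The fallback separates the two tasks. It sets out from 24 and comes back at 25.
Metal-free diimide reduction (2-nitrobenzenesulfonyl hydrazide, Et3N, CH2Cl2, rt) saturates the alkene without touching allylic C–O bonds. This gives (2S)-5-[(3R)-5,8-bis(benzyloxy)-1-oxo-3,4-dihydro-1H-isochromen-3-yl]pentan-2-yl (3R)-5-(benzyloxy)-3-hydroxy-3-methylpentanoate F4.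
The now non-allylic F4 is debenzylated with H2 and Pd(OH)2/C in EtOAc to give 25.

Further compounds
F1 | step 5 | N,N-diethyl-3,6-bis(methoxymethoxy)-2-(prop-2-en-1-yl)benzamide | C=CCc1c(OCOC)ccc(OCOC)c1C(=O)N(CC)CC
F2 | step 5 | N,N-diethyl-3,6-bis(methoxymethoxy)-2-(2-oxoethyl)benzamide | O=CCc1c(OCOC)ccc(OCOC)c1C(=O)N(CC)CC
F3 | step 14 | (3R)-5,8-bis(benzyloxy)-3-[(2E,4S)-4-hydroxypent-2-en-1-yl]-3,4-dihydro-1H-isochromen-1-one | C[C@H](O)/C=C/C[C@@H]1Cc2c(OCc3ccccc3)ccc(OCc3ccccc3)c2C(=O)O1
F4 | step 15 | (2S)-5-[(3R)-5,8-bis(benzyloxy)-1-oxo-3,4-dihydro-1H-isochromen-3-yl]pentan-2-yl (3R)-5-(benzyloxy)-3-hydroxy-3-methylpentanoate | C[C@@H](CCC[C@@H]1Cc2c(OCc3ccccc3)ccc(OCc3ccccc3)c2C(=O)O1)OC(=O)C[C@](C)(O)CCOCc1ccccc1
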